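Artelasticin is cut at the C6–CH2 and C8–CH2 bonds of ring A. C6 and C8 each sit ortho to a phenolic oxygen (O5 and O7), so both prenyl groups can be carried in on those oxygens as 1,1-dimethylallyl ethers and handed to carbon by two aromatic Claisen shifts in one Eu(fod)3-promoted operation, without any ring being formed. The precursor is a 3-prenylflavone with 2-methylbut-3-en-2-yl ethers on O5 and O7 and MOM ethers on the ring B phenols. To avoid etherifying the chelated 5-OH of a finished flavone, the tertiary ethers are introduced on the acetophenone as propargylic ethers, carried through a Baker–Venkataraman flavone synthesis, and semihydrogenated.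

Key step: step 7

Remark: the target is achiral; the only stereogenic intermediate (10) is racemic and loses its stereocenter on ring closure. 3-Chloro-3-methylbut-1-yne is taken as a purchased reagent.

Step 1
Reactants: 1 2,4-dihydroxybenzoic acid
Product: 3 2,4-bis(methoxymethoxy)benzoic acid, via MOM ester 2 (not isolated)
Conditions: NaH (3.3 equiv), MOMCl (3.3 equiv), DMF, 0 °C to rt; then 2 M aq NaOH, MeOH, 50 °C; 1 M HCl to pH 4 at 0 °C
Reagents that add atoms: chloromethyl methyl ether (MOMCl), COCCl; sodium hydroxide, [Na+].[OH-]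
Why: Williamson-type O-alkylation converts the carboxylate and both phenoxides into MOM derivatives, and saponification then cleaves only the labile MOM ester, because aryl MOM acetals are inert to base and survive a brief cold acidification to pH 4.

Step 2
Reactants: 4 2,4,6-trihydroxyacetophenone; 5 3-chloro-3-methylbut-1-yne (2.3 equiv)
Product: 6 1-[2-hydroxy-4,6-bis(2-methylbut-3-yn-2-yloxy)phenyl]ethan-1-one
Conditions: CuCl2·2H2O (1 mol %), DBU (2.5 equiv), MeCN, N2, 0 °C to rt
Reagents that add atoms: none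
Why: In this copper-catalysed propargylic etherification the copper acetylide of 5 ionises to an allenylidene that phenoxide captures at the tertiary carbon; the para hydroxyl and one ortho hydroxyl should react while the last one stays hydrogen-bonded to the acetyl group, as in other 2,4-di-O-alkylations of this ketone, and the ethers have no propargylic hydrogen for DBU to isomerise.

Step 3
Reactants: 6 1-[2-hydroxy-4,6-bis(2-methylbut-3-yn-2-yloxy)phenyl]ethan-1-one; 3 2,4-bis(methoxymethoxy)benzoic acid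
Product: 7 2-acetyl-3,5-bis(2-methylbut-3-yn-2-yloxy)phenyl 2,4-bis(methoxymethoxy)benzoate
Conditions: DCC, DMAP (cat.), CH2Cl2, 0 °C to rt
Reagents that add atoms: none
Why: Steglich esterification acylates the hindered, hydrogen-bonded phenol through the acylpyridinium intermediate under neutral conditions, so no HCl is generated that could cleave the MOM acetals.

Step 4
Reactants: 7 2-acetyl-3,5-bis(2-methylbut-3-yn-2-yloxy)phenyl 2,4-bis(methoxymethoxy)benzoate
Product: 8 1-[2,4-bis(methoxymethoxy)phenyl]-3-[2-hydroxy-4,6-bis(2-methylbut-3-yn-2-yloxy)phenyl]propane-1,3-dione (largely enolised)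
Conditions: KOtBu (2.2 equiv), THF, 0 °C to rt; then AcOH
Reagents that add atoms: none
Why: In the Baker–Venkataraman rearrangement the methyl ketone enolate attacks the neighbouring aryl ester intramolecularly (O to C acyl shift) and gives the stabilised diketonate; tert-butoxide does not attack the MOM or tertiary propargyl ethers.

Step 5
Reactants: 8 1-[2,4-bis(methoxymethoxy)phenyl]-3-[2-hydroxy-4,6-bis(2-methylbut-3-yn-2-yloxy)phenyl]propane-1,3-dione; 9 prenyl bromide (1-bromo-3-methylbut-2-ene, 1.1 equiv)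
Product: 11 2-[2,4-bis(methoxymethoxy)phenyl]-5,7-bis(2-methylbut-3-yn-2-yloxy)-3-(3-methylbut-2-en-1-yl)-4H-chromen-4-one, via C-prenyl diketone 10 (not isolated)
Conditions: K2CO3, acetone, reflux; then filter, PPTS (cat.), 4 Å MS, toluene, 70 °C
Reagents that add atoms: none
Why: C-alkylation of the soft 1,3-diketonate with the allylic bromide is followed by cyclodehydration (the ring A phenol adds to the aroyl carbonyl and the 2-hydroxychromanone loses water), the classical entry to 3-alkylflavones; PPTS in dry toluene is too weak to cleave MOM acetals or ionise the propargylic ethers, and the racemic stereocenter of 10 vanishes.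

Step 6
Reactants: 11 2-[2,4-bis(methoxymethoxy)phenyl]-5,7-bis(2-methylbut-3-yn-2-yloxy)-3-(3-methylbut-2-en-1-yl)-4H-chromen-4-one
Product: 12 2-[2,4-bis(methoxymethoxy)phenyl]-5,7-bis(2-methylbut-3-en-2-yloxy)-3-(3-methylbut-2-en-1-yl)-4H-chromen-4-one
Conditions: H2 (1 atm, 2 equiv uptake), Pd/CaCO3 poisoned with Pb(OAc)2 (Lindlar catalyst), quinoline, EtOAc, rt
Reagents that add atoms: none
Why: Lindlar semihydrogenation adds H2 to the two terminal alkynes and stops at the alkene on the lead-poisoned palladium surface, while the trisubstituted prenyl alkene and the chromone double bond are not reduced.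

Step 7
Reactants: 12 2-[2,4-bis(methoxymethoxy)phenyl]-5,7-bis(2-methylbut-3-en-2-yloxy)-3-(3-methylbut-2-en-1-yl)-4H-chromen-4-one
Product: 14 2-[2,4-bis(methoxymethoxy)phenyl]-5,7-dihydroxy-3,6,8-tris(3-methylbut-2-en-1-yl)-4H-chromen-4-one (artelasticin 2',4'-bis(methoxymethyl) ether), via 6-prenyl monoether 13 (not isolated)
Conditions: Eu(fod)3 [tris(6,6,7,7,8,8,8-heptafluoro-2,2-dimethyl-3,5-octanedionato)europium, trivalent europium] (15 mol %), NaHCO3, PhCl, argon, 70 °C, then 125 °C
Reagents that add atoms: none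
Why: Each O–C(CH3)2–CH=CH2 unit undergoes a concerted, chair-like aromatic Claisen [3,3] shift to the neighbouring ring A carbon and the dienone tautomerises, so the tertiary ether carbon becomes the (CH3)2C= terminus of a prenyl group on C6 or C8. The closest known reactions are Eu(fod)3-catalysed Claisen rearrangements of 5-O-allylated flavonoids and thermal rearrangements of 7-(1,1-dimethylallyloxy)chromones and coumarins to 8-prenyl phenols. No ring is closed and no stereocenter is created, so only site and order selectivity are needed. The europium Lewis acid is held between the C4 carbonyl and O5, so the O5 group should move first and at the lower temperature to C6, its only free ortho position because C4a is quaternary, giving 13. With C6 filled, the O7 group can rearomatise only after migrating to C8, which is also the intrinsically preferred site owing to the higher C7–C8 bond order of the chromone, and this shift is completed at 125 °C. Solid NaHCO3 buffers adventitious acid so that loss of isoprene from the tertiary ethers is suppressed and the C3 prenyl group and MOM acetals survive.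

Step 8
Reactants: 14 2-[2,4-bis(methoxymethoxy)phenyl]-5,7-dihydroxy-3,6,8-tris(3-methylbut-2-en-1-yl)-4H-chromen-4-one
Product: 15 artelasticin, 2-(2,4-dihydroxyphenyl)-5,7-dihydroxy-3,6,8-tris(3-methylbut-2-en-1-yl)-4H-chromen-4-one
Conditions: conc. aq HCl (cat.), MeOH–THF, 0 °C to rt
Reagents that add atoms: none
Why: Acid-catalysed acetal exchange with methanol releases both ring B phenols and dimethoxymethane; dilute acid at or below room temperature is chosen so that the ortho-prenyl phenols should not cyclise to chromans.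

Compound list
1 | 2,4-dihydroxybenzoic acid | O=C(O)c1ccc(O)cc1O | starting material
2 | methoxymethyl 2,4-bis(methoxymethoxy)benzoate | COCOC(=O)c1ccc(OCOC)cc1OCOC | intermediate
3 | 2,4-bis(methoxymethoxy)benzoic acid | O=C(O)c1ccc(OCOC)cc1OCOC | intermediate
4 | 2,4,6-trihydroxyacetophenone | CC(=O)c1c(O)cc(O)cc1O | starting material
5 | 3-chloro-3-methylbut-1-yne | CC(C)(Cl)C#C | starting material
6 | 1-[2-hydroxy-4,6-bis(2-methylbut-3-yn-2-yloxy)phenyl]ethan-1-one | CC(=O)c1c(O)cc(OC(C)(C)C#C)cc1OC(C)(C)C#C | intermediate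
7 | 2-acetyl-3,5-bis(2-methylbut-3-yn-2-yloxy)phenyl 2,4-bis(methoxymethoxy)benzoate | CC(=O)c1c(OC(=O)c2ccc(OCOC)cc2OCOC)cc(OC(C)(C)C#C)cc1OC(C)(C)C#C | intermediate
8 | 1-[2,4-bis(methoxymethoxy)phenyl]-3-[2-hydroxy-4,6-bis(2-methylbut-3-yn-2-yloxy)phenyl]propane-1,3-dione | O=C(CC(=O)c1ccc(OCOC)cc1OCOC)c1c(O)cc(OC(C)(C)C#C)cc1OC(C)(C)C#C | intermediate
9 | prenyl bromide (1-bromo-3-methylbut-2-ene) | CC(C)=CCBr | starting material
10 | 1-[2,4-bis(methoxymethoxy)phenyl]-3-[2-hydroxy-4,6-bis(2-methylbut-3-yn-2-yloxy)phenyl]-2-(3-methylbut-2-en-1-yl)propane-1,3-dione (racemic) | O=C(C(CC=C(C)C)C(=O)c1ccc(OCOC)cc1OCOC)c1c(O)cc(OC(C)(C)C#C)cc1OC(C)(C)C#C | intermediate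
11 | 2-[2,4-bis(methoxymethoxy)phenyl]-5,7-bis(2-methylbut-3-yn-2-yloxy)-3-(3-methylbut-2-en-1-yl)-4H-chromen-4-one | C#CC(C)(C)Oc1cc(OC(C)(C)C#C)c2c(=O)c(CC=C(C)C)c(-c3ccc(OCOC)cc3OCOC)oc2c1 | intermediate
12 | 2-[2,4-bis(methoxymethoxy)phenyl]-5,7-bis(2-methylbut-3-en-2-yloxy)-3-(3-methylbut-2-en-1-yl)-4H-chromen-4-one | C=CC(C)(C)Oc1cc(OC(C)(C)C=C)c2c(=O)c(CC=C(C)C)c(-c3ccc(OCOC)cc3OCOC)oc2c1 | intermediate
13 | 2-[2,4-bis(methoxymethoxy)phenyl]-5-hydroxy-7-(2-methylbut-3-en-2-yloxy)-3,6-bis(3-methylbut-2-en-1-yl)-4H-chromen-4-one | C=CC(C)(C)Oc1cc2oc(-c3ccc(OCOC)cc3OCOC)c(CC=C(C)C)c(=O)c2c(O)c1CC=C(C)C | intermediate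
14 | 2-[2,4-bis(methoxymethoxy)phenyl]-5,7-dihydroxy-3,6,8-tris(3-methylbut-2-en-1-yl)-4H-chromen-4-one | CC(C)=CCc1c(O)c(CC=C(C)C)c2oc(-c3ccc(OCOC)cc3OCOC)c(CC=C(C)C)c(=O)c2c1O | intermediate
15 | artelasticin, 2-(2,4-dihydroxyphenyl)-5,7-dihydroxy-3,6,8-tris(3-methylbut-2-en-1-yl)-4H-chromen-4-one (achiral) | CC(C)=CCc1c(O)c(CC=C(C)C)c2oc(-c3ccc(O)cc3O)c(CC=C(C)C)c(=O)c2c1O | target

Total step count: 8. Longest linear sequence: 7 steps (4 to 15 through steps 2 to 8).

Steps most likely to fail

Step 7. The tertiary allyl ethers may ionise and lose isoprene faster than they rearrange, or the O7 group may migrate before C6 has been occupied and end up misplaced. The fallback forms the two C–C bonds without a sigmatropic shift. It sets out from 12: Pd(PPh3)4 (zerovalent palladium) and morpholine in THF should remove both tertiary allyl groups to give 2-[2,4-bis(methoxymethoxy)phenyl]-5,7-dihydroxy-3-(3-methylbut-2-en-1-yl)-4H-chromen-4-one F1. Base-mediated nuclear C-prenylation of F1 with 9 (NaOMe, MeOH) then alkylates C6 and C8, the only free nucleophilic carbons of ring A. It proceeds through 2-[2,4-bis(methoxymethoxy)phenyl]-5,7-dihydroxy-3,6-bis(3-methylbut-2-en-1-yl)-4H-chromen-4-one F2 and 2-[2,4-bis(methoxymethoxy)phenyl]-5,7-dihydroxy-3,8-bis(3-methylbut-2-en-1-yl)-4H-chromen-4-one F3, which are resubmitted. The fallback comes back to the route at 14. It is less selective (O-alkylation competes) but does not depend on the ethers.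

Step 2. Etherification may stop at the para hydroxyl, run on to the third hydroxyl, or alkylate the electron-rich ring carbons. The fallback is a Tsuji–Trost O-allylation that installs the 1,1-dimethylallyl ethers directly. It sets out from 4: tert-butyl 2-methylbut-3-en-2-yl carbonate F4 (from 2-methylbut-3-en-2-ol, n-BuLi and Boc2O) with Pd(PPh3)4 (zerovalent palladium) in THF at 0 °C should give 1-[2-hydroxy-4,6-bis(2-methylbut-3-en-2-yloxy)phenyl]ethan-1-one F5 by kinetic attack of phenoxide at the more substituted allyl terminus. Steglich esterification with 3 then gives 2-acetyl-3,5-bis(2-methylbut-3-en-2-yloxy)phenyl 2,4-bis(methoxymethoxy)benzoate F6. Baker–Venkataraman rearrangement gives 1-[2,4-bis(methoxymethoxy)phenyl]-3-[2-hydroxy-4,6-bis(2-methylbut-3-en-2-yloxy)phenyl]propane-1,3-dione F7. C-prenylation with 9 and ring closure with K2CO3 alone in refluxing acetone, through 1-[2,4-bis(methoxymethoxy)phenyl]-3-[2-hydroxy-4,6-bis(2-methylbut-3-en-2-yloxy)phenyl]-2-(3-methylbut-2-en-1-yl)propane-1,3-dione F8, comes back to the route at 12, and step 6 is then not needed.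

Step 8. Acid may trigger cyclisation of a ring A phenol onto a neighbouring prenyl group (chroman formation) or addition of methanol to a prenyl alkene. The fallback moves the acid treatment ahead of alkyne reduction and rearrangement, where only the more acid-resistant tertiary propargyl ethers are present. It sets out from 11: methanolic HCl should give 2-(2,4-dihydroxyphenyl)-5,7-bis(2-methylbut-3-yn-2-yloxy)-3-(3-methylbut-2-en-1-yl)-4H-chromen-4-one F9. Lindlar semihydrogenation gives 2-(2,4-dihydroxyphenyl)-5,7-bis(2-methylbut-3-en-2-yloxy)-3-(3-methylbut-2-en-1-yl)-4H-chromen-4-one F10. The Eu(fod)3-promoted double Claisen rearrangement, through 2-(2,4-dihydroxyphenyl)-5-hydroxy-7-(2-methylbut-3-en-2-yloxy)-3,6-bis(3-methylbut-2-en-1-yl)-4H-chromen-4-one F11, then comes back to the route at 15 with no step after the rearrangement.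

Further compounds
F1 | step 7 | 2-[2,4-bis(methoxymethoxy)phenyl]-5,7-dihydroxy-3-(3-methylbut-2-en-1-yl)-4H-chromen-4-one | COCOc1ccc(-c2oc3cc(O)cc(O)c3c(=O)c2CC=C(C)C)c(OCOC)c1
F2 | step 7 | 2-[2,4-bis(methoxymethoxy)phenyl]-5,7-dihydroxy-3,6-bis(3-methylbut-2-en-1-yl)-4H-chromen-4-one | COCOc1ccc(-c2oc3cc(O)c(CC=C(C)C)c(O)c3c(=O)c2CC=C(C)C)c(OCOC)c1
F3 | step 7 | 2-[2,4-bis(methoxymethoxy)phenyl]-5,7-dihydroxy-3,8-bis(3-methylbut-2-en-1-yl)-4H-chromen-4-one | COCOc1ccc(-c2oc3c(CC=C(C)C)c(O)cc(O)c3c(=O)c2CC=C(C)C)c(OCOC)c1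
F4 | step 2 | tert-butyl 2-methylbut-3-en-2-yl carbonate | C=CC(C)(C)OC(=O)OC(C)(C)C
F5 | step 2 | 1-[2-hydroxy-4,6-bis(2-methylbut-3-en-2-yloxy)phenyl]ethan-1-one | CC(=O)c1c(O)cc(OC(C)(C)C=C)cc1OC(C)(C)C=C
F6 | step 2 | 2-acetyl-3,5-bis(2-methylbut-3-en-2-yloxy)phenyl 2,4-bis(methoxymethoxy)benzoate | CC(=O)c1c(OC(=O)c2ccc(OCOC)cc2OCOC)cc(OC(C)(C)C=C)cc1OC(C)(C)C=C
F7 | step 2 | 1-[2,4-bis(methoxymethoxy)phenyl]-3-[2-hydroxy-4,6-bis(2-methylbut-3-en-2-yloxy)phenyl]propane-1,3-dione | O=C(CC(=O)c1ccc(OCOC)cc1OCOC)c1c(O)cc(OC(C)(C)C=C)cc1OC(C)(C)C=C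
F8 | step 2 | 1-[2,4-bis(methoxymethoxy)phenyl]-3-[2-hydroxy-4,6-bis(2-methylbut-3-en-2-yloxy)phenyl]-2-(3-methylbut-2-en-1-yl)propane-1,3-dione (racemic) | O=C(C(CC=C(C)C)C(=O)c1ccc(OCOC)cc1OCOC)c1c(O)cc(OC(C)(C)C=C)cc1OC(C)(C)C=C
F9 | step 8 | 2-(2,4-dihydroxyphenyl)-5,7-bis(2-methylbut-3-yn-2-yloxy)-3-(3-methylbut-2-en-1-yl)-4H-chromen-4-one | C#CC(C)(C)Oc1cc(OC(C)(C)C#C)c2c(=O)c(CC=C(C)C)c(-c3ccc(O)cc3O)oc2c1
F10 | step 8 | 2-(2,4-dihydroxyphenyl)-5,7-bis(2-methylbut-3-en-2-yloxy)-3-(3-methylbut-2-en-1-yl)-4H-chromen-4-one | C=CC(C)(C)Oc1cc(OC(C)(C)C=C)c2c(=O)c(CC=C(C)C)c(-c3ccc(O)cc3O)oc2c1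
F11 | step 8 | 2-(2,4-dihydroxyphenyl)-5-hydroxy-7-(2-methylbut-3-en-2-yloxy)-3,6-bis(3-methylbut-2-en-1-yl)-4H-chromen-4-one | C=CC(C)(C)Oc1cc2oc(-c3ccc(O)cc3O)c(CC=C(C)C)c(=O)c2c(O)c1CC=C(C)C
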